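The target is cut through its seven-membered ring at C6–C7 and C9–C10: C6 and C10 are carbinol carbons on the adjacent ring-fusion atoms C5 and C1, and C7–C8(CH3)=C9 between them is an isobutene unit. One flask joins a trans-cyclopentane-1,2-dicarbaldehyde to 3-iodo-2-[(trimethylsilyl)methyl]prop-1-ene by Barbier allylation at C6 and Hosomi–Sakurai closure at C10; this forms both bonds, closes the seven-membered ring and sets the C6 carbinol centre. The precursor, made from (S)-allethrolone, is a cyclopentane with the quaternary C1 (methyl, formyl), a C2 silyl ether, a free tertiary C4 hydroxyl next to isopropyl, and the C5 formyl group trans to the C1 formyl group.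

Key step: step 10

Assumption: (S)-allethrolone 1 is available enantiopure (otherwise by lipase resolution of the commercial racemate); the C4 hydroxyl is carried unprotected from step 4 onward because the key step uses it as a chelating group.
Convention: atoms are numbered as in the hydroazulene (C1 quaternary ring-fusion carbon with CH3, C2 CHOAc, C3 CH2, C4 C(OH)iPr, C5 ring-fusion CH, C6 CHO-angeloyl, C7 CH2, C8 bearing CH3, C9, C10 CHOBz); β is the face of the C5 hydrogen, so the target has C1-CH3 α, C2-O β, C4-OH α, C4-iPr β, C6-O β, C10-O α.

Step 1
Reactants: 1 (S)-allethrolone; 2 (bromomethyl)chlorodimethylsilane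
Product: 3 (bromomethyl)dimethylsilyl ether of allethrolone
Conditions: Et3N, DMAP (cat.), CH2Cl2, 0 °C
Reagents that add atoms: (bromomethyl)chlorodimethylsilane 2, C[Si](C)(Cl)CBr
Why: O-silylation of the secondary allylic alcohol with a chlorosilane is routine and tethers the future C10 carbon to the C2 oxygen without touching the C2 stereocentre.

Step 2
Reactants: 3 (bromomethyl)dimethylsilyl ether of allethrolone
Product: 5 keto diol (C5 epimer mixture), via siloxane ketone 4 (not isolated)
Conditions: Bu3SnH, AIBN (cat.), PhH, 80 °C (slow addition); then KF, KHCO3, 30% H2O2, THF/MeOH, rt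
Reagents that add atoms: hydrogen peroxide, OO
Why: Stork-type silicon-tethered 5-exo-trig radical cyclisation of the nucleophilic α-silyl radical onto the enone β-carbon C1, followed by Tamao–Fleming oxidation; the short O–Si–CH2 tether reaches only the face of the C2 oxygen, so the quaternary C1 should form with C10 cis to O2, whereas hydrogen transfer to the C5 radical is not expected to be selective and C5 is settled in step 3.

Step 3
Reactants: 5 keto diol (C5 epimer mixture)
Product: 6 acetonide ketone with the C5 allyl group α
Conditions: Me2C(OMe)2, PPTS (cat.), CH2Cl2, rt; then DBU (cat.), rt; chromatography with recycling of the 5-epimer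
Reagents that add atoms: 2,2-dimethoxypropane, COC(C)(C)OC
Why: Acetalisation of the cis-1,3-diol protects both hydroxyls and gives a cis-fused bicycle in which base-mediated ketone α-epimerisation should place the C5 allyl group on the exo (α) face, away from the dioxane ring, the acetal oxygen being a poor leaving group for β-elimination.

Step 4
Reactants: 6 acetonide ketone; 7 isopropylmagnesium chloride
Product: 9 triol, via acetonide carbinol 8 (not isolated)
Conditions: iPrMgCl, CeCl3, THF, −78 °C; then 1 M aq. HCl, MeOH, rt
Reagents that add atoms: isopropylmagnesium chloride 7, CC(C)[Mg]Cl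
Why: Organocerium 1,2-addition (Imamoto conditions, which suppress enolisation and β-hydride reduction) to the 2-substituted cyclopentanone should occur anti to the adjacent C5 allyl group, that is from the β face, giving C4 with OH α and isopropyl β, and the acidic work-up hydrolyses the acetonide.

Step 5
Reactants: 9 triol
Product: 10 hydroxy aldehyde (C10 formyl)
Conditions: TEMPO (cat.), PhI(OAc)2, CH2Cl2, rt
Reagents that add atoms: none
Why: Oxoammonium (TEMPO) oxidation is selective for the primary C10 alcohol over the secondary C2 and tertiary C4 hydroxyls and stops at the aldehyde, which cannot enolise (quaternary C1) and cannot form a lactol with the trans-disposed C4 hydroxyl.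

Step 6
Reactants: 10 hydroxy aldehyde
Product: 11 C2 tert-butyldimethylsilyl ether
Conditions: TBSOTf, 2,6-lutidine, CH2Cl2, −78 °C
Reagents that add atoms: tert-butyldimethylsilyl triflate, CC(C)(C)[Si](C)(C)OS(=O)(=O)C(F)(F)F
Why: Silyl triflate silylation at low temperature should take the secondary C2 hydroxyl and leave the much more hindered tertiary C4 hydroxyl free, as the key step requires.

Step 7
Reactants: 11 C2 tert-butyldimethylsilyl ether
Product: 12 (E)-prop-1-enyl aldehyde
Conditions: [Ir(cod)(PMePh2)2]PF6 (cat., H2-activated), THF, rt
Reagents that add atoms: none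
Why: Cationic iridium hydride-catalysed allyl-to-propenyl isomerisation moves the terminal alkene by one position only, which makes C6 a vinylic carbon ready for cleavage and touches no stereocentre.

Step 8
Reactants: 12 (E)-prop-1-enyl aldehyde
Product: 13 trans-dialdehyde (used crude)
Conditions: O3, CH2Cl2, −78 °C; then PPh3, −78 °C to rt
Reagents that add atoms: ozone, [O-][O+]=O
Why: Ozonolysis with reductive work-up cleaves the propenyl alkene to the C6 aldehyde; the C5 centre α to it keeps the trans arrangement, which is also the thermodynamic one (formyl cis to the C4 hydroxyl, trans to isopropyl and to the C1 formyl group).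

Step 9
Reactants: 14 2-(chloromethyl)-3-(trimethylsilyl)prop-1-ene
Product: 15 3-iodo-2-[(trimethylsilyl)methyl]prop-1-ene
Conditions: NaI, acetone, rt (dark)
Reagents that add atoms: sodium iodide, [Na+].[I-]
Why: Finkelstein halide exchange of the allylic chloride is driven by precipitation of NaCl.

Step 10
Reactants: 13 trans-dialdehyde; 15 3-iodo-2-[(trimethylsilyl)methyl]prop-1-ene
Product: 17 8-methylene hydroazulene triol 2-TBS ether (6S; C10 epimer mixture), via Barbier adduct 16 (not isolated)
Conditions: SnF2, THF, 0 °C to rt; then BF3·OEt2, CH2Cl2, −78 to −40 °C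
Reagents that add atoms: 3-iodo-2-[(trimethylsilyl)methyl]prop-1-ene 15, C=C(CI)C[Si](C)(C)C
Why: SnF2 inserts into the allylic C–I bond of 15 to give an allyl fluorostannane of tetravalent tin, which adds in Barbier fashion through a closed six-membered transition state to the C6 aldehyde while that aldehyde is held in a six-membered chelate with the free C4 hydroxyl; BF3·OEt2 then activates the remaining C10 aldehyde and the allylsilane adds to it in SE2′ fashion through an open transition state, the β-silyl cation collapsing to the exocyclic methylene and Me3SiF. The closest known reaction type is the (3+4) annulation of 1,4-dicarbonyl compounds with 2-(silylmethyl)allyl halides as 2-methylenepropane-1,3-diyl dianion equivalents (Barbier allylation followed by intramolecular Hosomi–Sakurai addition). The seven-membered ring (C1, C5, C6, C7, C8, C9, C10) is closed by 7-exo-trig attack of the allylsilane on the C10 carbonyl, and the vicinal trans formyl groups on the cyclopentane make the ring fusion trans. C6 is set by the chelate, which is cis-fused to the cyclopentane and exposes the aldehyde face anti to C1, so the allyl group should enter there and give the 6S (β-oxygen) carbinol; a non-coordinating silyl ether at C4 would leave this face choice to an ambiguous Felkin preference between two quaternary neighbours; C10 is formed without control and is erased by oxidation in step 12. The step needs the first addition at C6 and not at C10, and carbonyl addition and not oxonium bridging: the C4 hydroxyl activates only the C6 aldehyde while the neopentyl C10 aldehyde is shielded by the non-coordinating C2 OTBS group, and the trans relationship makes a lactol or oxocarbenium ion between O6 and C10 a strained trans-fused bicyclo[3.3.0] system, so the free aldehyde should react.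

Step 11
Reactants: 17 8-methylene hydroazulene triol 2-TBS ether
Product: 18 C6 triethylsilyl ether
Conditions: TESCl, imidazole, CH2Cl2, −20 °C
Reagents that add atoms: chlorotriethylsilane, CC[Si](Cl)(CC)CC
Why: Silyl chloride silylation discriminates by steric access, so the C6 hydroxyl (next to the C5 methine) should react before the neopentyl C10 hydroxyl (next to quaternary C1) and the tertiary C4 hydroxyl, leaving C10 alone free for oxidation.

Step 12
Reactants: 18 C6 triethylsilyl ether
Product: 20 conjugated enone (C10 ketone and C8=C9 alkene with C8 methyl), via exo-methylene ketone 19 (not isolated)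
Conditions: Dess–Martin periodinane, pyridine, CH2Cl2, 0 °C to rt; then DBU, rt
Reagents that add atoms: none
Why: Dess–Martin oxidation converts both C10 epimers into one β,γ-unsaturated ketone, and DBU then moves the exocyclic alkene into conjugation through the C9 dienolate (γ-protonation at the exocyclic carbon), which creates the C8 methyl group and the C8=C9 alkene; C1 is quaternary, so no centre next to the ketone can epimerise.

Step 13
Reactants: 20 conjugated enone
Product: 21 10α-allylic alcohol
Conditions: NaBH4, CeCl3·7H2O, MeOH, −78 to −40 °C
Reagents that add atoms: none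
Why: Luche 1,2-reduction of the enone; hydride should be delivered on the β face, anti to the axial C1 methyl group that flanks the carbonyl, giving the pseudo-equatorial 10α (10S) alcohol without conjugate reduction.

Step 14
Reactants: 21 10α-allylic alcohol; 22 benzoyl chloride
Product: 23 C10 benzoate
Conditions: BzCl, pyridine, DMAP (cat.), CH2Cl2, rt
Reagents that add atoms: benzoyl chloride 22, O=C(Cl)c1ccccc1
Why: DMAP-catalysed acylation esterifies the only reactive (secondary allylic) hydroxyl with retention at C10, the tertiary C4 hydroxyl being too hindered to react.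

Step 15
Reactants: 23 C10 benzoate
Product: 24 C6 alcohol
Conditions: PPTS, MeOH/CH2Cl2, 0 °C
Reagents that add atoms: none
Why: Mild acid methanolysis removes the triethylsilyl ether at C6 much faster than the hindered tert-butyldimethylsilyl ether at C2 and leaves the allylic benzoate intact.

Step 16
Reactants: 24 C6 alcohol; 25 angelic acid
Product: 26 C6 angelate
Conditions: angelic acid, 2,4,6-trichlorobenzoyl chloride, Et3N, toluene, rt; then 24, 80 °C
Reagents that add atoms: angelic acid 25, C/C=C(/C)C(=O)O
Why: Esterification through the angelic 2,4,6-trichlorobenzoic mixed anhydride (Yamaguchi-type, run without DMAP) should acylate the hindered secondary C6 hydroxyl with retention at C6 and without Z-to-E isomerisation to the tiglate, while the tertiary C4 hydroxyl does not react.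

Step 17
Reactants: 26 C6 angelate
Product: 27 C2 alcohol
Conditions: HF·pyridine, pyridine, THF, 0 °C to rt
Reagents that add atoms: none
Why: Buffered fluoride cleavage of the silyl ether frees the C2 hydroxyl without affecting the angelate, the benzoate or the alkene.

Step 18
Reactants: 27 C2 alcohol; 28 acetic anhydride
Product: 29 target CNP0248576.1
Conditions: Ac2O, pyridine, DMAP (cat.), CH2Cl2, 0 °C to rt
Reagents that add atoms: acetic anhydride 28, CC(=O)OC(C)=O
Why: Acetylation of the secondary C2 hydroxyl with retention completes the target, the tertiary C4 hydroxyl being inert under these conditions.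

Compound list
1 | (S)-allethrolone, (4S)-4-hydroxy-3-methyl-2-(prop-2-enyl)cyclopent-2-en-1-one | C=CCC1=C(C)[C@@H](O)CC1=O | starting material
2 | (bromomethyl)chlorodimethylsilane | C[Si](C)(Cl)CBr | starting material
3 | (bromomethyl)dimethylsilyl ether of 1 at the C2 oxygen | C=CCC1=C(C)[C@@H](O[Si](C)(C)CBr)CC1=O | intermediate
4 | siloxane ketone, not isolated: cis-fused 2,2-dimethyl-1-oxa-2-silacyclopentane on C1–C2 (CH2 on C1 and O on C2 both β, C1 methyl α), C4 ketone, C5 allyl as epimer mixture | C=CCC1C(=O)C[C@@H]2O[Si](C)(C)C[C@]12C | intermediate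
5 | keto diol: C4 ketone, C2-OH β, C1 with CH3 α and CH2OH β, C5 allyl as epimer mixture | C=CCC1C(=O)C[C@H](O)[C@]1(C)CO | intermediate
6 | acetonide ketone: isopropylidene acetal of the C2/C10 diol (cis-fused 1,3-dioxane), C5 allyl α | C=CC[C@H]1C(=O)C[C@@H]2OC(C)(C)OC[C@]12C | intermediate
7 | isopropylmagnesium chloride | CC(C)[Mg]Cl | starting material
8 | acetonide carbinol, not isolated: as 6 with C4-OH α and isopropyl β | C=CC[C@H]1[C@](O)(C(C)C)C[C@@H]2OC(C)(C)OC[C@]12C | intermediate
9 | triol: C2-OH β, C10 CH2OH β, C4-OH α with isopropyl β, C5 allyl α | C=CC[C@H]1[C@](O)(C(C)C)C[C@H](O)[C@]1(C)CO | intermediate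
10 | hydroxy aldehyde: as 9 with C10 formyl | C=CC[C@H]1[C@](O)(C(C)C)C[C@H](O)[C@]1(C)C=O | intermediate
11 | C2 tert-butyldimethylsilyl ether of 10 | C=CC[C@H]1[C@](O)(C(C)C)C[C@H](O[Si](C)(C)C(C)(C)C)[C@]1(C)C=O | intermediate
12 | (E)-prop-1-enyl aldehyde | C/C=C/[C@H]1[C@](O)(C(C)C)C[C@H](O[Si](C)(C)C(C)(C)C)[C@]1(C)C=O | intermediate
13 | trans-cyclopentane-1,2-dicarbaldehyde: C5 formyl α, C1 formyl β and CH3 α, C2 OTBS β, C4-OH α (free) with isopropyl β | O=C[C@H]1[C@](O)(C(C)C)C[C@H](O[Si](C)(C)C(C)(C)C)[C@]1(C)C=O | intermediate
14 | 2-(chloromethyl)-3-(trimethylsilyl)prop-1-ene | C=C(CCl)C[Si](C)(C)C | starting material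
15 | 3-iodo-2-[(trimethylsilyl)methyl]prop-1-ene | C=C(CI)C[Si](C)(C)C | intermediate
16 | Barbier adduct, not isolated: 6S homoallylic alcohol carrying the allylsilane, C10 aldehyde intact | C=C(C[Si](C)(C)C)C[C@H](O)[C@H]1[C@](O)(C(C)C)C[C@H](O[Si](C)(C)C(C)(C)C)[C@]1(C)C=O | intermediate
17 | 8-methylene trans-hydroazulene-4,6,10-triol 2-TBS ether: 6β-OH (6S), 4α-OH, C10-OH as epimer mixture | O[C@H]1CC(=C)CC(O)[C@@]2(C)[C@@H](O[Si](C)(C)C(C)(C)C)C[C@@](O)(C(C)C)[C@H]12 | intermediate
18 | C6 triethylsilyl ether of 17 | CC[Si](CC)(CC)O[C@H]1CC(=C)CC(O)[C@@]2(C)[C@@H](O[Si](C)(C)C(C)(C)C)C[C@@](O)(C(C)C)[C@H]12 | intermediate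
19 | exo-methylene ketone, not isolated: C10 ketone, C8 exocyclic methylene | CC[Si](CC)(CC)O[C@H]1CC(=C)CC(=O)[C@@]2(C)[C@@H](O[Si](C)(C)C(C)(C)C)C[C@@](O)(C(C)C)[C@H]12 | intermediate
20 | conjugated enone: C10 ketone, C8=C9, C8 methyl | CC[Si](CC)(CC)O[C@H]1CC(C)=CC(=O)[C@@]2(C)[C@@H](O[Si](C)(C)C(C)(C)C)C[C@@](O)(C(C)C)[C@H]12 | intermediate
21 | 10α-allylic alcohol (10S) | CC[Si](CC)(CC)O[C@H]1CC(C)=C[C@H](O)[C@@]2(C)[C@@H](O[Si](C)(C)C(C)(C)C)C[C@@](O)(C(C)C)[C@H]12 | intermediate
22 | benzoyl chloride | O=C(Cl)c1ccccc1 | starting material
23 | C10 benzoate with C6 OTES and C2 OTBS | CC[Si](CC)(CC)O[C@H]1CC(C)=C[C@H](OC(=O)c3ccccc3)[C@@]2(C)[C@@H](O[Si](C)(C)C(C)(C)C)C[C@@](O)(C(C)C)[C@H]12 | intermediate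
24 | C6 alcohol: 6β-OH, C10 benzoate, C2 OTBS | O[C@H]1CC(C)=C[C@H](OC(=O)c3ccccc3)[C@@]2(C)[C@@H](O[Si](C)(C)C(C)(C)C)C[C@@](O)(C(C)C)[C@H]12 | intermediate
25 | angelic acid, (Z)-2-methylbut-2-enoic acid | C/C=C(/C)C(=O)O | starting material
26 | C6 angelate with C10 benzoate and C2 OTBS | C/C=C(/C)C(=O)O[C@H]1CC(C)=C[C@H](OC(=O)c3ccccc3)[C@@]2(C)[C@@H](O[Si](C)(C)C(C)(C)C)C[C@@](O)(C(C)C)[C@H]12 | intermediate
27 | C2 alcohol: 2β-OH, C6 angelate, C10 benzoate | C/C=C(/C)C(=O)O[C@H]1CC(C)=C[C@H](OC(=O)c3ccccc3)[C@@]2(C)[C@@H](O)C[C@@](O)(C(C)C)[C@H]12 | intermediate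
28 | acetic anhydride | CC(=O)OC(C)=O | starting material
29 | CNP0248576.1, (1R,2S,4R,5S,6S,10S) in the numbering used here: 2β-acetoxy, 4α-hydroxy, 6β-angeloyloxy, 10α-benzoyloxy | C/C=C(/C)C(=O)O[C@H]1CC(C)=C[C@H](OC(=O)c2ccccc2)[C@@]2(C)[C@@H](OC(C)=O)C[C@@](O)(C(C)C)[C@H]12 | target

Total step count: 18. Longest linear sequence: 17 steps (steps 1–8 and 10–18 from 1; step 9 prepares the annulation reagent).

Steps most likely to fail

Step 10. What may go wrong: loss of facial control at C6 if the allyltin species adds without chelation, first addition at the C10 aldehyde, protodesilylation of the allylsilane before ring closure, or sluggish closure of the seven-membered ring onto the neopentyl aldehyde. The fallback reverses the two events and separates them. It sets out from dialdehyde 13 and chloride 14: a chelation-controlled Hosomi–Sakurai addition of the allylsilane end (SnCl4, CH2Cl2, −78 °C, the C4-OH/C6=O chelate again directing attack anti to C1) should give the 2-(chloromethyl)allyl carbinol F1. An intramolecular Barbier allylation of the C10 aldehyde (indium powder, NaI, DMF/H2O; alternatively CrCl2 under Nozaki–Hiyama conditions) then closes the ring and comes back to the route at triol 17.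

Step 2. What may go wrong: hydrogen-atom transfer to the C5 radical from the α face, so that the whole burden falls on the equilibration of step 3, where an unfavourable equilibrium or β-elimination of the C2 oxygen would cut the supply of 6. The fallback forms the C5–C6 bond, not the C5–H bond, in the radical step. It sets out from silane 2, which is attached (Et3N, DMAP, CH2Cl2) to the allyl-free enone (S)-4-hydroxy-3-methylcyclopent-2-en-1-one F2, to be secured separately, for example by lipase resolution of the racemate; this gives the silyl ether F3. Stork-type radical cyclisation in the presence of CH2=CHCH2SnBu3 (Keck allylation; AIBN, PhH, 80 °C) should trap the C5 radical by allyl transfer on the face away from the new oxasilolane ring. The sequence comes back to the route at siloxane ketone 4, now as the C5 epimer needed, which is oxidised and acetalised as in steps 2 and 3 without equilibration.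

Step 13. What may go wrong: poor facial selectivity of hydride delivery at C10 (attack syn to the C1 methyl group), giving the 10β-alcohol. The fallback inverts the carbinol instead of relying on selective reduction. It sets out from enone 20: the 10β-alcohol F4 from the reduction is submitted to Mitsunobu esterification with benzoic acid (PPh3, DIAD, toluene, 0 °C to rt), which should install the benzoate with inversion and comes back to the route at benzoate 23.

Further compounds
F1 | step 10 | 2-(chloromethyl)allyl carbinol: 6S homoallylic alcohol of 13 bearing CH2C(=CH2)CH2Cl at C6, C10 aldehyde intact | C=C(CCl)C[C@H](O)[C@H]1[C@](O)(C(C)C)C[C@H](O[Si](C)(C)C(C)(C)C)[C@]1(C)C=O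
F2 | step 2 | (S)-4-hydroxy-3-methylcyclopent-2-en-1-one | O=C1C=C(C)[C@@H](O)C1
F3 | step 2 | (bromomethyl)dimethylsilyl ether of F2 | O=C1C=C(C)[C@@H](O[Si](C)(C)CBr)C1
F4 | step 13 | 10β-allylic alcohol (C10 epimer of 21) | CC[Si](CC)(CC)O[C@H]1CC(C)=C[C@@H](O)[C@@]2(C)[C@@H](O[Si](C)(C)C(C)(C)C)C[C@@](O)(C(C)C)[C@H]12
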